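**Retrosynthetic overview**

The strategy rests on the resorcinol ring C4a–C5–C6–C7–C8–C8a of the isochromanone. With oxygen on C6 and C8, the lactone carbonyl C1 on C8a and the carbinol C3 two carbons from C4a, the chain C3–C4–C4a–C5–C6–C7–C8–C8a–C1 carries oxygen on every second carbon, and both phenols must be delivered unprotected because the C10' methyl ether of the side chain rules out a late aryl ether cleavage.
Disconnections: lactone O2–C1 (acyl transfer from an acetonide-masked salicylate); arene bond C8a–C4a (aldol condensation of a diketo-dioxinone); C4a–C5 (acylation of a keto-dioxinone dianion by a β-silyloxy Weinreb amide); C1'–C2' (γ-alkylation of acetoacetate dianion); C8'–C9' (Grignard opening of (S)-propylene oxide).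
Ring order: the dioxinone ring is bought, the benzene ring is closed first (C8a–C4a), and the lactone is closed last (O2–C1).
Stereocentres: C10' (S) comes from (S)-propylene oxide; C3 (R) is set by RuCl2[(R)-BINAP] hydrogenation of a β-keto ester.

Key step: step 11

Remark: the hydrogenation in step 6 is assumed to show the facial preference known for simple 3-oxoalkanoates; the 3R assignment of 12 should be confirmed by Mosher ester analysis before the material is carried on. Locants C1–C8a and C1'–C11' refer to the target.

**Route**

Step 1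
Reactants: 1 (S)-propylene oxide; 2 7-bromohept-1-ene
Product: 4 (S)-dec-9-en-2-ol, via hept-6-enylmagnesium bromide 3 (not isolated)
Conditions: 2, Mg, THF, reflux; then CuBr·SMe2 (10 mol%), 1, THF, −30 → 0 °C; then 1 M HCl
Reagents that add atoms: none
Why: Copper-catalysed Grignard opening of a terminal epoxide is an SN2 attack at the unsubstituted CH2, so no bond at the stereocentre is broken and the S configuration of 1 is carried unchanged into 4.

Step 2
Reactants: 4 (S)-dec-9-en-2-ol
Product: 5 (S)-9-methoxydec-1-ene
Conditions: NaH, THF, 0 °C; MeI, 0 °C → rt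
Reagents that add atoms: iodomethane, CI
Why: Williamson etherification of the sodium alkoxide with iodomethane forms the O–CH3 bond only, so the carbinol configuration is untouched.

Step 3
Reactants: 5 (S)-9-methoxydec-1-ene
Product: 7 (S)-9-methoxydecan-1-ol, via B-[(S)-9-methoxydecyl]-9-borabicyclo[3.3.1]nonane 6 (not isolated)
Conditions: 9-BBN, THF, 0 °C → rt; then 3 M NaOH, 30% H2O2, 0 °C → rt
Reagents that add atoms: hydrogen peroxide, OO
Why: Hydroboration–oxidation with the bulky 9-BBN places boron on the terminal carbon of the monosubstituted alkene and oxidative migration gives the primary alcohol, while the methyl ether is inert.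

Step 4
Reactants: 7 (S)-9-methoxydecan-1-ol
Product: 8 (S)-1-bromo-9-methoxydecane
Conditions: CBr4, PPh3, CH2Cl2, 0 °C → rt
Reagents that add atoms: tetrabromomethane, BrC(Br)(Br)Br
Why: The Appel reaction converts an unhindered primary alcohol into the bromide by SN2 displacement of an alkoxyphosphonium ion under neutral conditions that leave the secondary methyl ether alone.

Step 5
Reactants: 8 (S)-1-bromo-9-methoxydecane; 9 methyl acetoacetate
Product: 11 methyl (S)-13-methoxy-3-oxotetradecanoate, via acetoacetate dianion 10 (not isolated)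
Conditions: 9 (1.5 equiv), NaH, THF, 0 °C; n-BuLi, 0 °C; then 8, 0 °C → rt; then 1 M HCl
Reagents that add atoms: none
Why: In the γ-alkylation of an acetoacetate dianion the terminal carbanion, formed last, is the most nucleophilic site and displaces the primary bromide by SN2, so only the γ-carbon is alkylated.

Step 6
Reactants: 11 methyl (S)-13-methoxy-3-oxotetradecanoate
Product: 12 methyl (3R,13S)-3-hydroxy-13-methoxytetradecanoate
Conditions: H2 (50 atm), RuCl2[(R)-BINAP] (1 mol%), MeOH, 50 °C
Reagents that add atoms: none
Why: In the Noyori asymmetric hydrogenation the β-keto ester chelates ruthenium and the (R)-BINAP ligand directs hydride to the face that gives the 3R alcohol, as with methyl 3-oxobutanoate; this is pure catalyst control because the C13 centre is ten bonds away.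

Step 7
Reactants: 12 methyl (3R,13S)-3-hydroxy-13-methoxytetradecanoate
Product: 13 (3R,13S)-3-hydroxy-N,13-dimethoxy-N-methyltetradecanamide
Conditions: MeNH(OMe)·HCl, i-PrMgCl, THF, −20 → 0 °C; then 1 M HCl
Reagents that add atoms: N,O-dimethylhydroxylamine hydrochloride, CNOC.Cl
Why: Weinreb amide formation by aminolysis of the methyl ester with the chloromagnesium amide made in the flask tolerates the free β-hydroxyl, which is only deprotonated, and touches no stereocentre.

Step 8
Reactants: 13 (3R,13S)-3-hydroxy-N,13-dimethoxy-N-methyltetradecanamide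
Product: 14 (3R,13S)-3-(tert-butyldimethylsilyloxy)-N,13-dimethoxy-N-methyltetradecanamide
Conditions: TBSCl, imidazole, DMF, rt
Reagents that add atoms: tert-butyldimethylsilyl chloride, CC(C)(C)[Si](C)(C)Cl
Why: Imidazole-promoted silylation of the secondary alcohol masks the C3 oxygen as an ether that is stable to the strong bases and the amine of steps 10 and 11 and is removable with fluoride.

Step 9
Reactants: 15 2,2,6-trimethyl-4H-1,3-dioxin-4-one
Product: 17 2,2-dimethyl-6-(2-oxopropyl)-4H-1,3-dioxin-4-one, via dioxinone lithium dienolate 16 (not isolated)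
Conditions: LiN(SiMe3)2, THF, −78 °C; AcCl (0.5 equiv), −78 °C; then 1 M HCl
Reagents that add atoms: acetyl chloride, CC(=O)Cl
Why: Kinetic deprotonation of the 6-methyl group gives the lithium dienolate, which is C-acylated at that carbon in a vinylogous Claisen condensation; the acid chloride is kept limiting because the more acidic product consumes a second equivalent of dienolate.

Step 10
Reactants: 17 2,2-dimethyl-6-(2-oxopropyl)-4H-1,3-dioxin-4-one; 14 (3R,13S)-3-(tert-butyldimethylsilyloxy)-N,13-dimethoxy-N-methyltetradecanamide
Product: 19 6-[(6R,16S)-6-(tert-butyldimethylsilyloxy)-16-methoxy-2,4-dioxoheptadecyl]-2,2-dimethyl-4H-1,3-dioxin-4-one, via keto-dioxinone dianion 18 (not isolated)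
Conditions: 17 (2 equiv), LiN(i-Pr)2 (4 equiv), THF, −78 °C; then 14, −78 → −40 °C; then cold 1 M HCl to pH 3; crude 19 used directly
Reagents that add atoms: none
Why: In this Claisen-type acylation the dianion reacts at its terminal, last-formed enolate carbon with the Weinreb amide, whose chelated tetrahedral adduct survives until the quench and so prevents a second addition; the product is a sensitive enol mixture and is therefore not purified.

Step 11
Reactants: 19 6-[(6R,16S)-6-(tert-butyldimethylsilyloxy)-16-methoxy-2,4-dioxoheptadecyl]-2,2-dimethyl-4H-1,3-dioxin-4-one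
Product: 21 7-hydroxy-2,2-dimethyl-5-[(2R,12S)-2-(tert-butyldimethylsilyloxy)-12-methoxytridecyl]-4H-1,3-benzodioxin-4-one, via cyclic aldol 20 (not isolated)
Conditions: Et3N, CH2Cl2, rt
Reagents that add atoms: none
Why: Et3N removes a proton from the doubly activated CH2 (future C7) between the dioxinone and the neighbouring ketone, and the extended dienolate attacks through the dioxinone α-carbon (future C8a) the distal ketone that carries the silyloxyalkyl chain (future C4a) to give carbinol 20, which loses water and tautomerises at C6 to the phenol. The closest known reaction type is the amine-promoted aldol condensation–aromatisation of 6-(2,4-dioxoalkyl)-1,3-dioxin-4-ones to acetonide-protected β-resorcylates, the laboratory version of polyketide aldol folding. The one ring closed is the benzene ring, by a 6-exo-trig aldol addition of C8a to the C4a carbonyl followed by dehydrative aromatisation. No stereocentre is made, since the carbinol carbon of 20 becomes aromatic, and C3 and C10' take no part. The selectivity needed is C–C closure from C8a onto C4a in preference to O-cyclisation to a pyranone or hemiketal, attack on the dioxinone carbonyl, or β-elimination of the C3 oxygen; the dioxinone secures it by holding C1 and the C8 enol oxygen in a ring of fixed cis geometry so that a single carbon nucleophile sits six atoms from a ketone, the weak amine base at room temperature avoids ketene formation, and the silyl ether keeps the C3 oxygen from acting as nucleophile or leaving group.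

Step 12
Reactants: 21 7-hydroxy-2,2-dimethyl-5-[(2R,12S)-2-(tert-butyldimethylsilyloxy)-12-methoxytridecyl]-4H-1,3-benzodioxin-4-one
Product: 23 (3R)-6,8-dihydroxy-3-[(10S)-10-methoxyundecyl]isochroman-1-one, via hydroxy benzodioxinone 22 (not isolated)
Conditions: Bu4NF (3 equiv), THF, 0 → 40 °C; then 1 M HCl
Reagents that add atoms: none
Why: Fluoride desilylation releases the C3 alkoxide, which attacks the benzodioxinone carbonyl C1 in a 6-exo-trig acyl substitution (intramolecular transesterification) whose tetrahedral intermediate expels acetone and the C8 phenoxide; the C3–O bond is never broken, so the R configuration is retained and the methyl ether is untouched.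

**Compound list**

1 | (S)-propylene oxide | C[C@H]1CO1 | starting material
2 | 7-bromohept-1-ene | C=CCCCCCBr | starting material
3 | hept-6-enylmagnesium bromide | C=CCCCCC[Mg]Br | intermediate
4 | (S)-dec-9-en-2-ol | C[C@H](O)CCCCCCC=C | intermediate
5 | (S)-9-methoxydec-1-ene | CO[C@@H](C)CCCCCCC=C | intermediate
6 | B-[(S)-9-methoxydecyl]-9-borabicyclo[3.3.1]nonane | CO[C@@H](C)CCCCCCCCB1C2CCCC1CCC2 | intermediate
7 | (S)-9-methoxydecan-1-ol | CO[C@@H](C)CCCCCCCCO | intermediate
8 | (S)-1-bromo-9-methoxydecane | CO[C@@H](C)CCCCCCCCBr | intermediate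
9 | methyl acetoacetate | COC(=O)CC(C)=O | starting material
10 | lithium sodium dianion of methyl acetoacetate | [Li+].[Na+].C=C([O-])C=C([O-])OC | intermediate
11 | methyl (S)-13-methoxy-3-oxotetradecanoate | CO[C@@H](C)CCCCCCCCCC(=O)CC(=O)OC | intermediate
12 | methyl (3R,13S)-3-hydroxy-13-methoxytetradecanoate | CO[C@@H](C)CCCCCCCCC[C@@H](O)CC(=O)OC | intermediate
13 | (3R,13S)-3-hydroxy-N,13-dimethoxy-N-methyltetradecanamide | CO[C@@H](C)CCCCCCCCC[C@@H](O)CC(=O)N(C)OC | intermediate
14 | (3R,13S)-3-(tert-butyldimethylsilyloxy)-N,13-dimethoxy-N-methyltetradecanamide | CO[C@@H](C)CCCCCCCCC[C@@H](O[Si](C)(C)C(C)(C)C)CC(=O)N(C)OC | intermediate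
15 | 2,2,6-trimethyl-4H-1,3-dioxin-4-one | CC1=CC(=O)OC(C)(C)O1 | starting material
16 | lithium dienolate of 2,2,6-trimethyl-4H-1,3-dioxin-4-one | [Li+].C=C1C=C([O-])OC(C)(C)O1 | intermediate
17 | 2,2-dimethyl-6-(2-oxopropyl)-4H-1,3-dioxin-4-one | CC(=O)CC1=CC(=O)OC(C)(C)O1 | intermediate
18 | dilithium dianion of 2,2-dimethyl-6-(2-oxopropyl)-4H-1,3-dioxin-4-one | [Li+].[Li+].C=C([O-])C=C1C=C([O-])OC(C)(C)O1 | intermediate
19 | 6-[(6R,16S)-6-(tert-butyldimethylsilyloxy)-16-methoxy-2,4-dioxoheptadecyl]-2,2-dimethyl-4H-1,3-dioxin-4-one | CO[C@@H](C)CCCCCCCCC[C@@H](O[Si](C)(C)C(C)(C)C)CC(=O)CC(=O)CC1=CC(=O)OC(C)(C)O1 | intermediate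
20 | 5-hydroxy-2,2-dimethyl-5-[(2R,12S)-2-(tert-butyldimethylsilyloxy)-12-methoxytridecyl]-5,6-dihydro-4H-1,3-benzodioxine-4,7(8H)-dione (both C5 epimers) | CO[C@@H](C)CCCCCCCCC[C@@H](O[Si](C)(C)C(C)(C)C)CC1(O)CC(=O)CC2=C1C(=O)OC(C)(C)O2 | intermediate
21 | 7-hydroxy-2,2-dimethyl-5-[(2R,12S)-2-(tert-butyldimethylsilyloxy)-12-methoxytridecyl]-4H-1,3-benzodioxin-4-one | CO[C@@H](C)CCCCCCCCC[C@@H](O[Si](C)(C)C(C)(C)C)Cc1cc(O)cc2OC(C)(C)OC(=O)c12 | intermediate
22 | 7-hydroxy-5-[(2R,12S)-2-hydroxy-12-methoxytridecyl]-2,2-dimethyl-4H-1,3-benzodioxin-4-one | CO[C@@H](C)CCCCCCCCC[C@@H](O)Cc1cc(O)cc2OC(C)(C)OC(=O)c12 | intermediate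
23 | (3R)-6,8-dihydroxy-3-[(10S)-10-methoxyundecyl]isochroman-1-one | CO[C@@H](C)CCCCCCCCC[C@@H]1Cc2cc(O)cc(O)c2C(=O)O1 | target

**Summary**

Total step count: 12. Longest linear sequence: 11 steps (steps 1–8 and 10–12); step 9 is a one-step side branch.

Steps most likely to fail:

1. Step 10. The strongly basic dianion may deprotonate the α-CH2 of the amide instead of adding to it, which stalls the acylation and can lead on to β-elimination of silanolate. Fallback: setting out from 14, the amide would be reduced with i-Bu2AlH (THF, −78 °C) to (3R,13S)-3-(tert-butyldimethylsilyloxy)-13-methoxytetradecanal F1. Aldehydes add carbon nucleophiles faster than they are enolised, so aldol addition of dianion 18 at −78 °C should give 6-[(4RS,6R,16S)-6-(tert-butyldimethylsilyloxy)-4-hydroxy-16-methoxy-2-oxoheptadecyl]-2,2-dimethyl-4H-1,3-dioxin-4-one F2 as a mixture of carbinol epimers. Oxidation of this β-hydroxy ketone with Dess–Martin periodinane (NaHCO3, CH2Cl2, rt) removes the extra stereocentre and comes back to the route at 19.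

2. Step 11. O-cyclisation or hemiketal formation may compete with the C-aldol, the dehydration of the aldol may stall, or silanolate may be eliminated next to the C4a ketone. Fallback: setting out from 19, heating in toluene with methanol (110 °C) would open the dioxinone by retro-[4+2] loss of acetone to an acylketene, trapped as methyl (9R,19S)-9-(tert-butyldimethylsilyloxy)-19-methoxy-3,5,7-trioxoicosanoate F3. In this open-chain triketo ester C8a is a free β-keto ester CH2, and the same C8a–C4a aldol condensation with Cs2CO3 in MeOH followed by mild acidification should give methyl 2,4-dihydroxy-6-[(2R,12S)-2-(tert-butyldimethylsilyloxy)-12-methoxytridecyl]benzoate F4. Bu4NF in THF then removes the silyl group and the C3 alkoxide displaces methoxide to close the lactone, so the route is rejoined at 23.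

3. Step 12. The acyl transfer may stay incomplete because the phenoxide formed para to the carbonyl-bearing carbon under fluoride lowers the electrophilicity of the dioxinone carbonyl. Fallback: setting out from 21, the silyl ether would be cleaved without base by HF·pyridine (THF, 0 °C → rt) and 22 would be isolated. Its acetonide ester would be saponified with LiOH (aqueous THF, 0 °C → rt) to the seco acid 2,4-dihydroxy-6-[(2R,12S)-2-hydroxy-12-methoxytridecyl]benzoic acid F5. Acidification (1 M HCl, then catalytic TsOH, CH2Cl2, rt, kept cool to avoid decarboxylation) would close the δ-lactone by acid-catalysed esterification with the C3–O bond intact, rejoining the route at 23.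

Further compounds
F1 | step 10 | (3R,13S)-3-(tert-butyldimethylsilyloxy)-13-methoxytetradecanal | CO[C@@H](C)CCCCCCCCC[C@@H](O[Si](C)(C)C(C)(C)C)CC=O
F2 | step 10 | 6-[(4RS,6R,16S)-6-(tert-butyldimethylsilyloxy)-4-hydroxy-16-methoxy-2-oxoheptadecyl]-2,2-dimethyl-4H-1,3-dioxin-4-one | CO[C@@H](C)CCCCCCCCC[C@@H](O[Si](C)(C)C(C)(C)C)CC(O)CC(=O)CC1=CC(=O)OC(C)(C)O1
F3 | step 11 | methyl (9R,19S)-9-(tert-butyldimethylsilyloxy)-19-methoxy-3,5,7-trioxoicosanoate | CO[C@@H](C)CCCCCCCCC[C@@H](O[Si](C)(C)C(C)(C)C)CC(=O)CC(=O)CC(=O)CC(=O)OC
F4 | step 11 | methyl 2,4-dihydroxy-6-[(2R,12S)-2-(tert-butyldimethylsilyloxy)-12-methoxytridecyl]benzoate | CO[C@@H](C)CCCCCCCCC[C@@H](O[Si](C)(C)C(C)(C)C)Cc1cc(O)cc(O)c1C(=O)OC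
F5 | step 12 | 2,4-dihydroxy-6-[(2R,12S)-2-hydroxy-12-methoxytridecyl]benzoic acid | CO[C@@H](C)CCCCCCCCC[C@@H](O)Cc1cc(O)cc(O)c1C(=O)O
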